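**Plan**

- Retrosynthetic cuts: the C11–O aryl ether bond, the C9–C11 bond, the C3–C4 bond of ring A, and the two bonds from C10 to C1 and to its methyl group.
- Enabling feature (drimane numbering; ring A = C1–C5 and C10, ring B = C5–C10): the gem-dimethyl carbon C4 lies next to the C3 carbonyl, so C4 can start as an isopropenyl carbon and C3 as an aldehyde. Ring B, with its C8 methyl, C7=C8 olefin and C5 stereocentre, is the carvone ring.
- Forward order: ring B is bought as (S)-carvone, C10 is made quaternary by two enolate alkylations, ring A is closed by a hydrogen-atom-transfer radical cyclization, C11 is added at C9, the coumarin is attached and C3 is oxidised last.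
- Stereochemistry: C5 comes from (S)-carvone. C10 is set by methylating last, anti to the isopropenyl group, which leaves the side chain cis to it and forces a cis ring fusion. C9 is set by hydroboration of a 9(11)-methylene group from the convex face of the cis-decalin.

Key step: step 4

Remark: β denotes the face of the C10 methyl group. Read from the SMILES, the target has the C10 methyl, H5 and H9 all β (cis-fused decalin, CH2OAr α). The C3 carbinol of 8–13 is written as one epimer for definiteness; either epimer serves, because step 8 oxidises it.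

**Route**

Step 1
Reactants: 1 (S)-(+)-carvone; 2 2-(2-bromoethyl)-1,3-dioxolane
Product: 4 (5S,6R)-6-[2-(1,3-dioxolan-2-yl)ethyl]-2-methyl-5-(prop-1-en-2-yl)cyclohex-2-en-1-one, via lithium dienolate of carvone 3 (not isolated)
Conditions: LiN(iPr)2, THF, −78 °C; then 2, DMPU, −78 °C → rt
Reagents that add atoms: none
Why: Kinetic deprotonation at the α′-carbon gives the cross-conjugated lithium dienolate, which should be alkylated by the primary bromide in the polar cosolvent (enolate SN2 alkylation); the chain is expected mainly trans to isopropenyl, but this centre is planarised again in step 2, so its configuration is immaterial.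

Step 2
Reactants: 4
Product: 6 (5R,6S)-6-[2-(1,3-dioxolan-2-yl)ethyl]-2,6-dimethyl-5-(prop-1-en-2-yl)cyclohex-2-en-1-one, via lithium dienolate of the monoalkylated ketone 5 (not isolated)
Conditions: LiN(iPr)2, THF, −78 °C; then MeI, −78 → 0 °C
Reagents that add atoms: iodomethane, CI
Why: The tetrasubstituted dienolate should be methylated on the face opposite the neighbouring isopropenyl group (diastereoselective enolate alkylation), so the methyl group ends up trans and the acetal chain cis to isopropenyl, which fixes the quaternary centre that becomes C10.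

Step 3
Reactants: 6
Product: 7 3-[(1S,6R)-1,3-dimethyl-2-oxo-6-(prop-1-en-2-yl)cyclohex-3-en-1-yl]propanal
Conditions: 1 M aq. HCl, THF, rt
Reagents that add atoms: water, O
Why: Dilute aqueous acid should hydrolyse the dioxolane to the aldehyde (acetal hydrolysis) without affecting the enone, the isopropenyl group or the quaternary centre.

Step 4
Reactants: 7
Product: 8 (4aR,6S,8aS)-6-hydroxy-2,5,5,8a-tetramethyl-4a,5,6,7,8,8a-hexahydronaphthalen-1(4H)-one (cis-fused 3-hydroxy-11-nordrim-7-en-9-one)
Conditions: Fe(acac)3 (20 mol%), PhSiH3, degassed EtOH, 60 °C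
Reagents that add atoms: none
Why: Fe(acac)3 and PhSiH3 form an iron hydride that transfers a hydrogen atom to the CH2 terminus of the isopropenyl group, which becomes the second C4 methyl and leaves a nucleophilic tertiary radical at C4. This radical adds to the carbonyl carbon of the tethered aldehyde, forming C3–C4 and closing ring A in a 6-exo-trig mode through a chair-like transition state; the alkoxy radical is then reduced by divalent iron and protonated by ethanol, which regenerates trivalent iron. The closest known reaction type is the iron-hydride MHAT reductive radical cyclization of alkenes onto tethered ketones and aldehydes. The only new stereocentre is the C3 carbinol, governed by the preference of the aldehyde oxygen for a pseudo-equatorial position in the chair and of no consequence later; C5 and C10 are already fixed in 7 with the chain and isopropenyl group cis, so the fusion can only be cis. The step needs hydrogen-atom transfer to the electron-rich 1,1-disubstituted olefin and ring closure faster than reduction of the radical: the conjugated trisubstituted enone olefin is a poor MHAT acceptor, and the enone carbons can be reached from C4 only through a four-membered ring, so the aldehyde is the sole acceptor within reach.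

Step 5
Reactants: 8
Product: 9 (2S,4aS,8aS)-1,1,4a,6-tetramethyl-5-methylidene-1,2,3,4,4a,5,8,8a-octahydronaphthalen-2-ol
Conditions: Ph3PCH3Br, KOtBu (excess), toluene, 90 °C
Reagents that add atoms: methyltriphenylphosphonium bromide, C[P+](c1ccccc1)(c1ccccc1)c1ccccc1.[Br-]
Why: Excess methylenetriphenylphosphorane at elevated temperature should methylenate the hindered C9 ketone (Wittig olefination), which has no α-hydrogen at C10; the C3 hydroxyl is only deprotonated and no stereocentre is touched.

Step 6
Reactants: 9
Product: 11 (2S,4aS,5R,8aS)-5-(hydroxymethyl)-1,1,4a,6-tetramethyl-1,2,3,4,4a,5,8,8a-octahydronaphthalen-2-ol, via bis(9-BBN) adduct 10 (not isolated)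
Conditions: 9-BBN (3 equiv), THF, 0 → 50 °C; then NaOH, H2O2, 0 °C → rt
Reagents that add atoms: hydrogen peroxide, OO
Why: 9-BBN should add to the exocyclic 1,1-disubstituted terminus of the diene with boron on C11 and hydrogen on C9, sparing the trisubstituted C7=C8 olefin (hydroboration–oxidation); hydrogen is expected from the convex β face because ring A, with C1 and the C4 methyl lying under C9, screens the α face, so H9 becomes β and the CH2OH group α after oxidation with retention.

Step 7
Reactants: 11; 12 umbelliferone (7-hydroxycoumarin)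
Product: 13 7-{[(1R,4aS,6S,8aS)-6-hydroxy-2,5,5,8a-tetramethyl-1,4,4a,5,6,7,8,8a-octahydronaphthalen-1-yl]methoxy}-2H-chromen-2-one
Conditions: PPh3, DIAD, THF, 0 °C → rt
Reagents that add atoms: none
Why: The acidic phenol should be alkylated by the activated primary C11 alcohol (Mitsunobu etherification), while the secondary C3 hydroxyl beside the gem-dimethyl carbon is too hindered to react; C9 is not involved.

Step 8
Reactants: 13
Product: 14 7-{[(1R,4aS,8aS)-2,5,5,8a-tetramethyl-6-oxo-1,4,4a,5,6,7,8,8a-octahydronaphthalen-1-yl]methoxy}-2H-chromen-2-one (CNP0262399.3)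
Conditions: Dess–Martin periodinane, CH2Cl2, rt
Reagents that add atoms: none
Why: The hypervalent iodine reagent should oxidise the C3 carbinol to the ketone (Dess–Martin oxidation) under near-neutral conditions that spare the coumarin, the aryl ether and the olefin and cannot epimerise C5, C9 or C10.

**Compound list**

1 | (S)-(+)-carvone | CC1=CC[C@H](C(C)=C)CC1=O | starting material
2 | 2-(2-bromoethyl)-1,3-dioxolane | BrCCC1OCCO1 | starting material
3 | lithium dienolate of carvone | CC1=CC[C@H](C(C)=C)C=C1O[Li] | intermediate
4 | (5S,6R)-6-[2-(1,3-dioxolan-2-yl)ethyl]-2-methyl-5-(prop-1-en-2-yl)cyclohex-2-en-1-one | CC1=CC[C@H](C(C)=C)[C@@H](CCC2OCCO2)C1=O | intermediate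
5 | lithium dienolate of the monoalkylated ketone | CC1=CC[C@H](C(C)=C)C(CCC2OCCO2)=C1O[Li] | intermediate
6 | (5R,6S)-6-[2-(1,3-dioxolan-2-yl)ethyl]-2,6-dimethyl-5-(prop-1-en-2-yl)cyclohex-2-en-1-one | CC1=CC[C@H](C(C)=C)[C@](C)(CCC2OCCO2)C1=O | intermediate
7 | 3-[(1S,6R)-1,3-dimethyl-2-oxo-6-(prop-1-en-2-yl)cyclohex-3-en-1-yl]propanal | CC1=CC[C@H](C(C)=C)[C@](C)(CCC=O)C1=O | intermediate
8 | (4aR,6S,8aS)-6-hydroxy-2,5,5,8a-tetramethyl-4a,5,6,7,8,8a-hexahydronaphthalen-1(4H)-one | CC1=CC[C@@H]2C(C)(C)[C@@H](O)CC[C@]2(C)C1=O | intermediate
9 | (2S,4aS,8aS)-1,1,4a,6-tetramethyl-5-methylidene-1,2,3,4,4a,5,8,8a-octahydronaphthalen-2-ol | CC1=CC[C@@H]2C(C)(C)[C@@H](O)CC[C@]2(C)C1=C | intermediate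
10 | bis(9-BBN) adduct of 9 (C11–B alkylborane, C3–O–B borinate) | CC1=CC[C@@H]2C(C)(C)[C@@H](OB3C4CCCC3CCC4)CC[C@]2(C)[C@@H]1CB1C2CCCC1CCC2 | intermediate
11 | (2S,4aS,5R,8aS)-5-(hydroxymethyl)-1,1,4a,6-tetramethyl-1,2,3,4,4a,5,8,8a-octahydronaphthalen-2-ol | CC1=CC[C@@H]2C(C)(C)[C@@H](O)CC[C@]2(C)[C@@H]1CO | intermediate
12 | umbelliferone | O=c1ccc2ccc(O)cc2o1 | starting material
13 | 7-{[(1R,4aS,6S,8aS)-6-hydroxy-2,5,5,8a-tetramethyl-1,4,4a,5,6,7,8,8a-octahydronaphthalen-1-yl]methoxy}-2H-chromen-2-one | CC1=CC[C@@H]2C(C)(C)[C@@H](O)CC[C@]2(C)[C@@H]1COc1ccc2ccc(=O)oc2c1 | intermediate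
14 | 7-{[(1R,4aS,8aS)-2,5,5,8a-tetramethyl-6-oxo-1,4,4a,5,6,7,8,8a-octahydronaphthalen-1-yl]methoxy}-2H-chromen-2-one | CC1=CC[C@@H]2C(C)(C)C(=O)CC[C@]2(C)[C@@H]1COc1ccc2ccc(=O)oc2c1 | target

Total step count: 8. Longest linear sequence: 8 steps (1 → 14).

**Steps most likely to fail**

Step 4. Addition of the tertiary radical to the aldehyde is reversible, so simple reduction of the radical to an isopropyl group, hydrogen abstraction next to the aldehyde, or silane reduction of the aldehyde may outrun ring closure. The fallback changes the acceptor and its oxidation level. Setting out from 7, I2 in aqueous NH3/THF should convert the aldehyde into 3-[(1S,6R)-1,3-dimethyl-2-oxo-6-(prop-1-en-2-yl)cyclohex-3-en-1-yl]propanenitrile F1. The same Fe(acac)3/PhSiH3 conditions should then close ring A by 6-exo-dig addition of the C4 radical to the nitrile carbon, a known MHAT alkene–nitrile cyclization. The product is the cis-fused 3-imino-11-nordrim-7-en-9-one F2, which is not isolated but hydrolysed on acidic work-up to the cis-fused (4aR,8aS)-11-nordrim-7-ene-3,9-dione F3. NaBH4 in MeOH/CH2Cl2 at −78 °C should reduce the saturated C3 ketone ahead of the hindered conjugated C9 ketone and bring the route back to 8.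

Step 6. Delivery of hydrogen to C9 may discriminate poorly between the two faces, or the borane may engage the hindered conjugated diene sluggishly. The fallback sets C9 through a C–C bond-forming event followed by a stereospecific hydrogenolysis; it still relies on convex-face attack, but by a different reagent at a different stage. Setting out from 8, Me3SI/n-BuLi (THF, 0 °C) should add the sulfonium ylide to the C9 carbonyl from the convex β face (Corey–Chaykovsky epoxidation) to give the spiro vinyl epoxide F4, with C11 β and oxygen α. Pd2(dba)3, PBu3, HCO2H and Et3N in dioxane should then open it: zerovalent palladium ionises the allylic C9–O bond anti to oxygen and the hydride is passed from palladium to C9 on the β face. This inversion places the CH2OH group α and rejoins the route at 11.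

Step 1. Slow SN2 reaction at the β-alkoxy primary bromide may allow proton exchange between enolate and product (polyalkylation) and E2 loss of HBr from the electrophile. The fallback builds the chain from a reactive allyl electrophile. Setting out from 1, the dienolate 3 and allyl bromide should give (5S,6R)-6-allylcarvone F5. Deprotonation with LiN(iPr)2 gives the lithium dienolate of 6-allylcarvone F6, and MeI, again entering anti to isopropenyl, gives (5R,6S)-2,6-dimethyl-6-(prop-2-en-1-yl)-5-(prop-1-en-2-yl)cyclohex-2-en-1-one F7. Disiamylborane (Sia2BH, THF, 0 °C) should hydroborate the monosubstituted olefin in preference to the hindered isopropenyl group, giving the disiamyl(alkyl)borane F8. NaOH/H2O2 then gives (5R,6S)-6-(3-hydroxypropyl)-2,6-dimethyl-5-(prop-1-en-2-yl)cyclohex-2-en-1-one F9. Dess–Martin periodinane oxidises the primary alcohol, and would also restore any enone carbonyl reduced by the borane, returning the route to 7.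

**Further compounds**

F1 | step 4 | 3-[(1S,6R)-1,3-dimethyl-2-oxo-6-(prop-1-en-2-yl)cyclohex-3-en-1-yl]propanenitrile | CC1=CC[C@H](C(C)=C)[C@](C)(CCC#N)C1=O
F2 | step 4 | cis-fused 3-imino-11-nordrim-7-en-9-one (not isolated) | CC1=CC[C@@H]2C(C)(C)C(=N)CC[C@]2(C)C1=O
F3 | step 4 | cis-fused (4aR,8aS)-11-nordrim-7-ene-3,9-dione | CC1=CC[C@@H]2C(C)(C)C(=O)CC[C@]2(C)C1=O
F4 | step 6 | spiro vinyl epoxide of 8 at C9 (C11 β, O α) | CC1=CC[C@@H]2C(C)(C)[C@@H](O)CC[C@]2(C)[C@@]13CO3
F5 | step 1 | (5S,6R)-6-allylcarvone | CC1=CC[C@H](C(C)=C)[C@@H](CC=C)C1=O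
F6 | step 1 | lithium dienolate of 6-allylcarvone | CC1=CC[C@H](C(C)=C)C(CC=C)=C1O[Li]
F7 | step 1 | (5R,6S)-2,6-dimethyl-6-(prop-2-en-1-yl)-5-(prop-1-en-2-yl)cyclohex-2-en-1-one | CC1=CC[C@H](C(C)=C)[C@](C)(CC=C)C1=O
F8 | step 1 | disiamyl(alkyl)borane from F7 | CC1=CC[C@H](C(C)=C)[C@](C)(CCCB(C(C)C(C)C)C(C)C(C)C)C1=O
F9 | step 1 | (5R,6S)-6-(3-hydroxypropyl)-2,6-dimethyl-5-(prop-1-en-2-yl)cyclohex-2-en-1-one | CC1=CC[C@H](C(C)=C)[C@](C)(CCCO)C1=O
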